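Assumption: LiC≡CH·H2NCH2CH2NH2 and the L-fructose-derived Shi ketone are taken as commercially available; ring positions in the bicyclic compounds follow 1-benzoxepine numbering (O1, C2, C3, C4, C5, C5a, C6, C7, C8, C9, C9a).

**Retrosynthetic overview**
1. The last C–C bond is the central CH2–CH2 bond, made by nickel-hydride hydroalkylation of exocyclic alkene 20 (fragment A, the 3,7-diacetoxy half) with primary iodide 39 (fragment B, the 3-silyloxy-7-acetoxy half); O-desilylation ends the route.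
2. Fragment A: the C7 carbinol (axial oxygen) comes from MeLi/CeCl3 addition to α-methylene ketone 18, made from bicyclic β-keto ester 15.
3. Fragment B: the C7 carbinol (equatorial oxygen) comes from epoxidation and LiAlH4 opening of exocyclic alkene 35; the CH2I group comes from the pivalate.
4. In each fragment the oxepane ring and the cyclohexane ring form together in one silyl-triflate cascade of an (S,S,S)-bis-epoxide, ended by a silyl enol ether (A) or an allylsilane (B).
5. Both bis-epoxides come from Shi epoxidation of E-dienes built from the common E-alkenyl iodide 5, itself made by zirconium-catalysed carboalumination–iodination of 6-methylhept-5-en-1-yne.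

**Route**

Common steps (steps 1–2)

Step 1
Reactants: 1 5-bromo-2-methylpent-2-ene; 2 lithium acetylide–ethane-1,2-diamine complex (LiC≡CH·H2NCH2CH2NH2)
Product: 3 6-methylhept-5-en-1-yne
Conditions: DMSO, 10 → 25 °C
Reagents that add atoms: none
Why: SN2 alkylation of the acetylide by the primary homoallylic bromide in a dipolar aprotic solvent (acetylide alkylation), with no stereocentre formed.

Step 2
Reactants: 3 6-methylhept-5-en-1-yne
Product: 5 (1E)-1-iodo-2,6-dimethylhepta-1,5-diene, via alkenylalane 4 (not isolated)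
Conditions: AlMe3 (2 equiv), Cp2ZrCl2 (20 mol %), CH2Cl2, 0 → 25 °C; then I2, THF, −30 → 0 °C
Reagents that add atoms: trimethylaluminium C[Al](C)C; iodine II
Why: Zirconium-catalysed Negishi carboalumination adds methyl and aluminium syn across the terminal alkyne (methyl on the internal carbon), and iodinolysis with retention fixes the E trisubstituted alkene.

Fragment A (steps 3–11)

Step 3
Reactants: 5 (1E)-1-iodo-2,6-dimethylhepta-1,5-diene; 6 methyl 3-bromopropanoate
Product: 8 methyl (4E)-5,9-dimethyldeca-4,8-dienoate, via alkylzinc bromide 7 (not isolated)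
Conditions: 6, Zn dust, I2 (5 mol %), DMA, 70 °C; then 5, Pd(PPh3)4 (3 mol %), THF, 45 °C
Reagents that add atoms: none
Why: Zinc insertion gives the ester-stabilised zinc homoenolate, which couples with the alkenyl iodide in a palladium-catalysed Negishi coupling with retention of the E geometry.

Step 4
Reactants: 8 methyl (4E)-5,9-dimethyldeca-4,8-dienoate
Product: 9 methyl 3-[(2S,3S)-3-{2-[(2S)-3,3-dimethyloxiran-2-yl]ethyl}-3-methyloxiran-2-yl]propanoate
Conditions: L-fructose-derived Shi ketone (40 mol %), KHSO5 (as 2KHSO5·KHSO4·K2SO4), K2CO3, Bu4NHSO4, MeCN/CH2(OMe)2/aq Na2B4O7–Na2EDTA buffer (pH 10.5), 0 °C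
Reagents that add atoms: potassium peroxymonosulfate [K+].[O-]S(=O)(=O)OO
Why: Shi asymmetric epoxidation (chiral dioxirane, spiro transition state) oxidises both electron-rich trisubstituted alkenes with the same facial sense and sets the three S epoxide carbons that become C3, C5a and C9a.

Step 5
Reactants: 9 (S,S,S)-bis-epoxy ester; 10 methyl acetate
Product: 12 methyl 5-[(2S,3S)-3-{2-[(2S)-3,3-dimethyloxiran-2-yl]ethyl}-3-methyloxiran-2-yl]-3-oxopentanoate, via methyl lithioacetate 11 (not isolated)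
Conditions: LiN(i-Pr)2 (3.2 equiv), 10 (3.3 equiv), THF, −78 °C; then 9, −78 → −30 °C; aq NH4Cl
Reagents that add atoms: none
Why: Crossed Claisen condensation driven by deprotonation of the β-keto ester product, run cold enough that the trisubstituted epoxides are not opened.

Step 6
Reactants: 12 bis-epoxy β-keto ester
Product: 13 methyl (2Z)-3-{[tert-butyl(dimethyl)silyl]oxy}-5-[(2S,3S)-3-{2-[(2S)-3,3-dimethyloxiran-2-yl]ethyl}-3-methyloxiran-2-yl]pent-2-enoate
Conditions: NaH, THF, 0 °C; then TBSCl, 0 → 25 °C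
Reagents that add atoms: tert-butyl(chloro)dimethylsilane CC(C)(C)[Si](C)(C)Cl
Why: O-silylation of the chelated sodium enolate (silyl enol ether formation) gives the π-nucleophile that ends the cascade; the enol ether geometry is not carried into a stereocentre.

Step 7
Reactants: 13 bis-epoxy silyl enol ether
Product: 15 methyl (3S,5aS,6S,9aS)-3-hydroxy-2,2,5a-trimethyl-7-oxodecahydro-1-benzoxepine-6-carboxylate, via trimethylsilyl ether 14 (not isolated)
Conditions: TMSOTf (1.3 equiv), 2,6-di-tert-butyl-4-methylpyridine, CH2Cl2, −78 °C; then 1 M HCl, THF, 0 °C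
Reagents that add atoms: none
Why: Silyl-triflate-initiated epoxide-opening oxa/carbacyclisation cascade in which the internal epoxide oxygen attacks the tertiary carbon of the silyl-activated terminal epoxide and the enol ether carbon then opens the resulting oxonium at its tertiary carbon with inversion through a chair transition state, giving the trans-fused oxepane–cyclohexanone with C3 and C9a retained from the epoxides, C5a set by inversion and the epimerisable ester equatorial.

Step 8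
Reactants: 15 bicyclic β-keto ester
Product: 16 methyl (3S,5aS,9aS)-3-hydroxy-7-methoxy-2,2,5a-trimethyl-2,3,4,5,5a,8,9,9a-octahydro-1-benzoxepine-6-carboxylate
Conditions: Me3SiCHN2, MeOH/toluene, 25 °C
Reagents that add atoms: (trimethylsilyl)diazomethane C[Si](C)(C)C=[N+]=[N-]
Why: Diazoalkane O-methylation of the acidic enol of the cyclic β-keto ester, which leaves the non-acidic C3 alcohol untouched and removes the C6 stereocentre on purpose.

Step 9
Reactants: 16 methyl enol ether ester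
Product: 18 (3S,5aS,9aS)-3-hydroxy-2,2,5a-trimethyl-6-methylideneoctahydro-1-benzoxepin-7(2H)-one, via allylic alcohol 17 (not isolated)
Conditions: i-Bu2AlH (4.5 equiv), CH2Cl2, −78 → 0 °C; then 1 M HCl, THF, 25 °C
Reagents that add atoms: water O
Why: Hydride reduction of the vinylogous carbonate to the allylic alcohol followed by acid-promoted loss of water and enol ether hydrolysis (reduction–hydrolysis transposition of a β-alkoxy enoate, Stork–Danheiser type) gives the α-methylene ketone without creating a stereocentre.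

Step 10
Reactants: 18 α-methylene ketone
Product: 19 (3S,5aS,7R,9aS)-2,2,5a,7-tetramethyl-6-methylidenedecahydro-1-benzoxepine-3,7-diol
Conditions: MeLi (3.5 equiv), CeCl3 (3.5 equiv, anhydrous), THF, −78 °C
Reagents that add atoms: methyllithium [Li]C
Why: Organocerium 1,2-addition (Imamoto conditions) avoids enolisation and conjugate addition, and the methyl group enters equatorially from the face opposite the axial C5a methyl, setting C7 as R with an axial hydroxyl.

Step 11
Reactants: 19 diol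
Product: 20 (3S,5aS,7R,9aS)-2,2,5a,7-tetramethyl-6-methylidenedecahydro-1-benzoxepine-3,7-diyl diacetate (fragment A)
Conditions: Ac2O (10 equiv), DMAP (2 equiv), Et3N, toluene, 60 °C
Reagents that add atoms: acetic anhydride CC(=O)OC(C)=O
Why: DMAP-catalysed acylation under forcing, non-acidic conditions esterifies both the secondary and the hindered tertiary allylic alcohol without ionising the latter.

Fragment B (steps 12–24)

Step 12
Reactants: 5 (1E)-1-iodo-2,6-dimethylhepta-1,5-diene; 21 oxirane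
Product: 23 (3E)-4,8-dimethylnona-3,7-dien-1-ol, via alkenyllithium 22 (not isolated)
Conditions: t-BuLi (2.05 equiv), Et2O, −78 °C; then 21 (3 equiv), −78 → 0 °C; aq NH4Cl
Reagents that add atoms: none
Why: Iodine–lithium exchange with t-BuLi proceeds with retention of the E alkene geometry, and the configurationally stable alkenyllithium opens oxirane by SN2 attack (epoxide ring-opening homologation), adding the two-carbon alcohol arm.

Step 13
Reactants: 23 (3E)-4,8-dimethylnona-3,7-dien-1-ol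
Product: 24 (6E)-9-iodo-2,6-dimethylnona-2,6-diene
Conditions: PPh3, I2, imidazole, CH2Cl2, 0 °C
Reagents that add atoms: iodine II
Why: Appel-type iodination of the primary alcohol through the alkoxyphosphonium ion, with no effect on the alkenes.

Step 14
Reactants: 24 (6E)-9-iodo-2,6-dimethylnona-2,6-diene; 25 prop-2-yn-1-ol
Product: 27 (6E)-7,11-dimethyldodeca-6,10-dien-2-yn-1-ol, via dilithiated propargyl alcohol 26 (not isolated)
Conditions: 25, n-BuLi (2.05 equiv), THF, −78 → 0 °C; then 24, DMPU, 0 → 25 °C; aq NH4Cl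
Reagents that add atoms: none
Why: The dianion of propargyl alcohol is alkylated at its more nucleophilic carbon terminus by the primary iodide (acetylide alkylation), with DMPU favouring substitution over elimination.

Step 15
Reactants: 27 (6E)-7,11-dimethyldodeca-6,10-dien-2-yn-1-ol
Product: 29 (2Z,6E)-3-iodo-7,11-dimethyldodeca-2,6,10-trien-1-ol, via cyclic vinylaluminate 28 (not isolated)
Conditions: NaAlH2(OCH2CH2OMe)2 (1.5 equiv), THF, 0 → 25 °C; EtOAc; then I2, THF, −78 → 0 °C
Reagents that add atoms: iodine II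
Why: Hydroxyl-directed trans-hydroalumination of the propargylic alcohol places aluminium on C3 in a five-membered aluminate, and iodinolysis with retention gives the Z iodoalkene with iodine cis to the CH2OH group.

Step 16
Reactants: 29 (2Z,6E)-3-iodo-7,11-dimethyldodeca-2,6,10-trien-1-ol
Product: 30 (2Z,6E)-3-iodo-7,11-dimethyldodeca-2,6,10-trien-1-yl 2,2-dimethylpropanoate
Conditions: t-BuCOCl, pyridine, DMAP (cat.), CH2Cl2, 0 °C
Reagents that add atoms: 2,2-dimethylpropanoyl chloride CC(C)(C)C(Cl)=O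
Why: Acylation of the primary allylic alcohol gives a pivalate that further deactivates the iodoalkene toward epoxidation and is removed later by LiAlH4.

Step 17
Reactants: 30 iodo triene pivalate
Product: 31 (2Z)-5-[(2S,3S)-3-{2-[(2S)-3,3-dimethyloxiran-2-yl]ethyl}-3-methyloxiran-2-yl]-3-iodopent-2-en-1-yl 2,2-dimethylpropanoate
Conditions: L-fructose-derived Shi ketone (40 mol %), KHSO5 (as 2KHSO5·KHSO4·K2SO4), K2CO3, Bu4NHSO4, MeCN/CH2(OMe)2/aq Na2B4O7–Na2EDTA buffer (pH 10.5), 0 °C
Reagents that add atoms: potassium peroxymonosulfate [K+].[O-]S(=O)(=O)OO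
Why: Shi asymmetric epoxidation is chemoselective for the two electron-rich trisubstituted alkenes over the electron-poor iodoalkene bearing an allylic ester, and sets the three S epoxide carbons.

Step 18
Reactants: 31 bis-epoxy alkenyl iodide
Product: 32 (2Z)-5-[(2S,3S)-3-{2-[(2S)-3,3-dimethyloxiran-2-yl]ethyl}-3-methyloxiran-2-yl]-3-[(trimethylsilyl)methyl]pent-2-en-1-yl 2,2-dimethylpropanoate
Conditions: Me3SiCH2MgCl, ZnCl2, THF, 0 °C; then 31, Pd(PPh3)4 (5 mol %), THF, 25 °C
Reagents that add atoms: chloro[(trimethylsilyl)methyl]magnesium C[Si](C)(C)C[Mg]Cl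
Why: Palladium-catalysed Negishi coupling of the alkenyl iodide with the mild silylmethylzinc reagent proceeds with retention, giving the allylsilane with CH2SiMe3 cis to CH2OPiv while epoxides and pivalate survive.

Step 19
Reactants: 32 bis-epoxy allylsilane
Product: 34 [(3S,5aS,6R,9aS)-3-hydroxy-2,2,5a-trimethyl-7-methylidenedecahydro-1-benzoxepin-6-yl]methyl 2,2-dimethylpropanoate, via trimethylsilyl ether 33 (not isolated)
Conditions: TMSOTf (1.3 equiv), 2,6-di-tert-butyl-4-methylpyridine, CH2Cl2, −78 °C; then 0.5 M HCl, THF, 0 °C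
Reagents that add atoms: none
Why: The same epoxide-opening oxa/carbacyclisation cascade, ended by the allylsilane, gives the exocyclic methylene regiospecifically, and the chair transition state with the CH2OPiv group trans to the chain places it equatorial (C6 R) on a trans-fused bicycle.

Step 20
Reactants: 34 bicyclic alcohol
Product: 35 [(3S,5aS,6R,9aS)-3-{[tert-butyl(dimethyl)silyl]oxy}-2,2,5a-trimethyl-7-methylidenedecahydro-1-benzoxepin-6-yl]methyl 2,2-dimethylpropanoate
Conditions: TBSOTf, 2,6-lutidine, CH2Cl2, −78 → 0 °C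
Reagents that add atoms: tert-butyldimethylsilyl trifluoromethanesulfonate CC(C)(C)[Si](C)(C)OS(=O)(=O)C(F)(F)F
Why: Silylation with the reactive silyl triflate protects the hindered C3 alcohol that must stay unacetylated in the target.

Step 21
Reactants: 35 exocyclic alkene
Product: 36 [(3S,5aS,6R,7S,9aS)-3-{[tert-butyl(dimethyl)silyl]oxy}-2,2,5a-trimethyloctahydro-2H-spiro[1-benzoxepine-7,2'-oxiran]-6-yl]methyl 2,2-dimethylpropanoate (oxirane oxygen equatorial)
Conditions: mCPBA, NaHCO3, CH2Cl2, 0 °C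
Reagents that add atoms: 3-chloroperoxybenzoic acid OOC(=O)c1cccc(Cl)c1
Why: Prilezhaev epoxidation takes place from the equatorial face opposite the axial C5a methyl, placing the oxirane oxygen equatorial and its CH2 axial.

Step 22
Reactants: 36 spiro-epoxide
Product: 37 (3S,5aS,6R,7S,9aS)-3-{[tert-butyl(dimethyl)silyl]oxy}-6-(hydroxymethyl)-2,2,5a,7-tetramethyldecahydro-1-benzoxepin-7-ol
Conditions: LiAlH4, THF, 0 → 50 °C
Reagents that add atoms: none
Why: Hydride opens the epoxide by SN2 attack at its CH2 carbon, giving the axial methyl and equatorial tertiary hydroxyl (C7 S), and the same reagent cleaves the pivalate reductively.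

Step 23
Reactants: 37 diol
Product: 38 (3S,5aS,6S,7S,9aS)-3-{[tert-butyl(dimethyl)silyl]oxy}-6-(iodomethyl)-2,2,5a,7-tetramethyldecahydro-1-benzoxepin-7-ol
Conditions: PPh3, I2, imidazole, toluene/MeCN, 25 → 60 °C
Reagents that add atoms: iodine II
Why: Appel-type iodination is selective for the primary alcohol because the tertiary alcohol cannot undergo SN2 displacement.

Step 24
Reactants: 38 iodo alcohol
Product: 39 (3S,5aS,6S,7S,9aS)-3-{[tert-butyl(dimethyl)silyl]oxy}-6-(iodomethyl)-2,2,5a,7-tetramethyldecahydro-1-benzoxepin-7-yl acetate (fragment B)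
Conditions: Ac2O, DMAP, Et3N, CH2Cl2, 40 °C
Reagents that add atoms: acetic anhydride CC(=O)OC(C)=O
Why: DMAP-catalysed acetylation of the equatorial tertiary alcohol, with the silyl ether and the hindered primary iodide unaffected.

Fragment union and end game

Step 25
Reactants: 20 fragment A; 39 fragment B
Product: 40 (3S,5aS,6S,7R,9aS)-6-{2-[(3S,5aS,6S,7S,9aS)-7-(acetyloxy)-3-{[tert-butyl(dimethyl)silyl]oxy}-2,2,5a,7-tetramethyldecahydro-1-benzoxepin-6-yl]ethyl}-2,2,5a,7-tetramethyldecahydro-1-benzoxepine-3,7-diyl diacetate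
Conditions: NiBr2(diglyme) (10 mol %), 4,4'-di-tert-butyl-2,2'-bipyridine (12 mol %), (EtO)2MeSiH (2.5 equiv), KF (2.5 equiv), DMA/THF, 30 °C; 20 (1.3 equiv), 39 (1.0 equiv)
Reagents that add atoms: none
Why: Proposed new method: a bipyridine-ligated nickel hydride (from the NiBr2 precatalyst, the silane and fluoride) should add syn and anti-Markovnikov across the exocyclic C6=CH2 bond of 20 from the face opposite the two axial groups (C5a methyl and C7 acetoxy), which sets C6 as S with the new CH2 equatorial and gives a primary alkylnickel that cannot chain-walk (both neighbours of C6 are quaternary) or lose acetate (the acetoxy group is γ to nickel), while monovalent nickel turns iodide 39 into a primary radical by halogen abstraction, and radical capture gives a dialkyl trivalent nickel species that forms the central CH2–CH2 bond by reductive elimination; the closest known reaction type is nickel-hydride-catalysed anti-Markovnikov hydroalkylation of unhindered terminal alkenes with primary alkyl iodides, which has not been shown for an exocyclic 1,1-disubstituted alkene flanked by two quaternary carbons or used for substrate-controlled creation of a ring stereocentre.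

Step 26
Reactants: 40 silyl ether of the target
Product: 41 (3S,5aS,6S,7R,9aS)-6-{2-[(3S,5aS,6S,7S,9aS)-7-(acetyloxy)-3-hydroxy-2,2,5a,7-tetramethyldecahydro-1-benzoxepin-6-yl]ethyl}-2,2,5a,7-tetramethyldecahydro-1-benzoxepine-3,7-diyl diacetate
Conditions: HF·pyridine, pyridine/THF, 0 → 25 °C
Reagents that add atoms: none
Why: Fluoride-mediated cleavage of the Si–O bond under buffered conditions removes the silyl ether while the secondary and tertiary acetates stay in place and no stereocentre is touched.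

**Compound list**
1 | 5-bromo-2-methylpent-2-ene | CC(C)=CCCBr | starting material
2 | lithium acetylide–ethane-1,2-diamine complex | [Li]C#C.NCCN | starting material
3 | 6-methylhept-5-en-1-yne | CC(C)=CCCC#C | intermediate
4 | [(1E)-2,6-dimethylhepta-1,5-dien-1-yl]dimethylalumane | CC(C)=CCC/C(C)=C/[Al](C)C | intermediate (not isolated)
5 | (1E)-1-iodo-2,6-dimethylhepta-1,5-diene | CC(C)=CCC/C(C)=C/I | intermediate
6 | methyl 3-bromopropanoate | COC(=O)CCBr | starting material
7 | bromo(3-methoxy-3-oxopropyl)zinc | COC(=O)CC[Zn]Br | intermediate (not isolated)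
8 | methyl (4E)-5,9-dimethyldeca-4,8-dienoate | COC(=O)CC/C=C(\C)CCC=C(C)C | intermediate
9 | methyl 3-[(2S,3S)-3-{2-[(2S)-3,3-dimethyloxiran-2-yl]ethyl}-3-methyloxiran-2-yl]propanoate | COC(=O)CC[C@@H]1O[C@@]1(C)CC[C@@H]1OC1(C)C | intermediate
10 | methyl acetate | CC(=O)OC | starting material
11 | methyl lithioacetate (lithium 1-methoxyethen-1-olate) | [Li]OC(=C)OC | intermediate (not isolated)
12 | methyl 5-[(2S,3S)-3-{2-[(2S)-3,3-dimethyloxiran-2-yl]ethyl}-3-methyloxiran-2-yl]-3-oxopentanoate | COC(=O)CC(=O)CC[C@@H]1O[C@@]1(C)CC[C@@H]1OC1(C)C | intermediate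
13 | methyl (2Z)-3-{[tert-butyl(dimethyl)silyl]oxy}-5-[(2S,3S)-3-{2-[(2S)-3,3-dimethyloxiran-2-yl]ethyl}-3-methyloxiran-2-yl]pent-2-enoate | COC(=O)/C=C(\O[Si](C)(C)C(C)(C)C)CC[C@@H]1O[C@@]1(C)CC[C@@H]1OC1(C)C | intermediate
14 | methyl (3S,5aS,6S,9aS)-2,2,5a-trimethyl-7-oxo-3-[(trimethylsilyl)oxy]decahydro-1-benzoxepine-6-carboxylate | C[Si](C)(C)O[C@H]1CC[C@]2(C)[C@H](CCC(=O)[C@H]2C(=O)OC)OC1(C)C | intermediate (not isolated)
15 | methyl (3S,5aS,6S,9aS)-3-hydroxy-2,2,5a-trimethyl-7-oxodecahydro-1-benzoxepine-6-carboxylate | O[C@H]1CC[C@]2(C)[C@H](CCC(=O)[C@H]2C(=O)OC)OC1(C)C | intermediate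
16 | methyl (3S,5aS,9aS)-3-hydroxy-7-methoxy-2,2,5a-trimethyl-2,3,4,5,5a,8,9,9a-octahydro-1-benzoxepine-6-carboxylate | O[C@H]1CC[C@]2(C)[C@H](CCC(OC)=C2C(=O)OC)OC1(C)C | intermediate
17 | (3S,5aS,9aS)-6-(hydroxymethyl)-7-methoxy-2,2,5a-trimethyl-2,3,4,5,5a,8,9,9a-octahydro-1-benzoxepin-3-ol | O[C@H]1CC[C@]2(C)[C@H](CCC(OC)=C2CO)OC1(C)C | intermediate (not isolated)
18 | (3S,5aS,9aS)-3-hydroxy-2,2,5a-trimethyl-6-methylideneoctahydro-1-benzoxepin-7(2H)-one | O[C@H]1CC[C@]2(C)[C@H](CCC(=O)C2=C)OC1(C)C | intermediate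
19 | (3S,5aS,7R,9aS)-2,2,5a,7-tetramethyl-6-methylidenedecahydro-1-benzoxepine-3,7-diol | O[C@H]1CC[C@]2(C)[C@H](CC[C@@](C)(O)C2=C)OC1(C)C | intermediate
20 | (3S,5aS,7R,9aS)-2,2,5a,7-tetramethyl-6-methylidenedecahydro-1-benzoxepine-3,7-diyl diacetate (fragment A) | CC(=O)O[C@H]1CC[C@]2(C)[C@H](CC[C@@](C)(OC(C)=O)C2=C)OC1(C)C | intermediate
21 | oxirane | C1CO1 | starting material
22 | [(1E)-2,6-dimethylhepta-1,5-dien-1-yl]lithium | [Li]/C=C(\C)CCC=C(C)C | intermediate (not isolated)
23 | (3E)-4,8-dimethylnona-3,7-dien-1-ol | OCC/C=C(\C)CCC=C(C)C | intermediate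
24 | (6E)-9-iodo-2,6-dimethylnona-2,6-diene | ICC/C=C(\C)CCC=C(C)C | intermediate
25 | prop-2-yn-1-ol | C#CCO | starting material
26 | lithium 3-lithioprop-2-yn-1-olate | [Li]OCC#C[Li] | intermediate (not isolated)
27 | (6E)-7,11-dimethyldodeca-6,10-dien-2-yn-1-ol | OCC#CCC/C=C(\C)CCC=C(C)C | intermediate
28 | sodium 3-[(3E)-4,8-dimethylnona-3,7-dien-1-yl]-2,2-bis(2-methoxyethoxy)-2,5-dihydro-1,2-oxaaluminol-2-uide | [Na+].COCCO[Al-]1(OCCOC)OCC=C1CC/C=C(\C)CCC=C(C)C | intermediate (not isolated)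
29 | (2Z,6E)-3-iodo-7,11-dimethyldodeca-2,6,10-trien-1-ol | OC/C=C(I)/CC/C=C(\C)CCC=C(C)C | intermediate
30 | (2Z,6E)-3-iodo-7,11-dimethyldodeca-2,6,10-trien-1-yl 2,2-dimethylpropanoate | CC(C)(C)C(=O)OC/C=C(I)/CC/C=C(\C)CCC=C(C)C | intermediate
31 | (2Z)-5-[(2S,3S)-3-{2-[(2S)-3,3-dimethyloxiran-2-yl]ethyl}-3-methyloxiran-2-yl]-3-iodopent-2-en-1-yl 2,2-dimethylpropanoate | CC(C)(C)C(=O)OC/C=C(I)/CC[C@@H]1O[C@@]1(C)CC[C@@H]1OC1(C)C | intermediate
32 | (2Z)-5-[(2S,3S)-3-{2-[(2S)-3,3-dimethyloxiran-2-yl]ethyl}-3-methyloxiran-2-yl]-3-[(trimethylsilyl)methyl]pent-2-en-1-yl 2,2-dimethylpropanoate | CC(C)(C)C(=O)OC/C=C(C[Si](C)(C)C)/CC[C@@H]1O[C@@]1(C)CC[C@@H]1OC1(C)C | intermediate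
33 | {(3S,5aS,6R,9aS)-2,2,5a-trimethyl-7-methylidene-3-[(trimethylsilyl)oxy]decahydro-1-benzoxepin-6-yl}methyl 2,2-dimethylpropanoate | CC(C)(C)C(=O)OC[C@H]1[C@]2(C)CC[C@H](O[Si](C)(C)C)C(C)(C)O[C@H]2CCC1=C | intermediate (not isolated)
34 | [(3S,5aS,6R,9aS)-3-hydroxy-2,2,5a-trimethyl-7-methylidenedecahydro-1-benzoxepin-6-yl]methyl 2,2-dimethylpropanoate | CC(C)(C)C(=O)OC[C@H]1[C@]2(C)CC[C@H](O)C(C)(C)O[C@H]2CCC1=C | intermediate
35 | [(3S,5aS,6R,9aS)-3-{[tert-butyl(dimethyl)silyl]oxy}-2,2,5a-trimethyl-7-methylidenedecahydro-1-benzoxepin-6-yl]methyl 2,2-dimethylpropanoate | CC(C)(C)C(=O)OC[C@H]1[C@]2(C)CC[C@H](O[Si](C)(C)C(C)(C)C)C(C)(C)O[C@H]2CCC1=C | intermediate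
36 | [(3S,5aS,6R,7S,9aS)-3-{[tert-butyl(dimethyl)silyl]oxy}-2,2,5a-trimethyloctahydro-2H-spiro[1-benzoxepine-7,2'-oxiran]-6-yl]methyl 2,2-dimethylpropanoate | CC(C)(C)C(=O)OC[C@H]1[C@]2(C)CC[C@H](O[Si](C)(C)C(C)(C)C)C(C)(C)O[C@H]2CC[C@@]13CO3 | intermediate
37 | (3S,5aS,6R,7S,9aS)-3-{[tert-butyl(dimethyl)silyl]oxy}-6-(hydroxymethyl)-2,2,5a,7-tetramethyldecahydro-1-benzoxepin-7-ol | OC[C@H]1[C@]2(C)CC[C@H](O[Si](C)(C)C(C)(C)C)C(C)(C)O[C@H]2CC[C@]1(C)O | intermediate
38 | (3S,5aS,6S,7S,9aS)-3-{[tert-butyl(dimethyl)silyl]oxy}-6-(iodomethyl)-2,2,5a,7-tetramethyldecahydro-1-benzoxepin-7-ol | IC[C@H]1[C@]2(C)CC[C@H](O[Si](C)(C)C(C)(C)C)C(C)(C)O[C@H]2CC[C@]1(C)O | intermediate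
39 | (3S,5aS,6S,7S,9aS)-3-{[tert-butyl(dimethyl)silyl]oxy}-6-(iodomethyl)-2,2,5a,7-tetramethyldecahydro-1-benzoxepin-7-yl acetate (fragment B) | IC[C@H]1[C@]2(C)CC[C@H](O[Si](C)(C)C(C)(C)C)C(C)(C)O[C@H]2CC[C@]1(C)OC(C)=O | intermediate
40 | (3S,5aS,6S,7R,9aS)-6-{2-[(3S,5aS,6S,7S,9aS)-7-(acetyloxy)-3-{[tert-butyl(dimethyl)silyl]oxy}-2,2,5a,7-tetramethyldecahydro-1-benzoxepin-6-yl]ethyl}-2,2,5a,7-tetramethyldecahydro-1-benzoxepine-3,7-diyl diacetate | CC(=O)O[C@H]1CC[C@]2(C)[C@H](CC[C@@](C)(OC(C)=O)[C@H]2CC[C@H]2[C@]3(C)CC[C@H](O[Si](C)(C)C(C)(C)C)C(C)(C)O[C@H]3CC[C@]2(C)OC(C)=O)OC1(C)C | intermediate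
41 | (3S,5aS,6S,7R,9aS)-6-{2-[(3S,5aS,6S,7S,9aS)-7-(acetyloxy)-3-hydroxy-2,2,5a,7-tetramethyldecahydro-1-benzoxepin-6-yl]ethyl}-2,2,5a,7-tetramethyldecahydro-1-benzoxepine-3,7-diyl diacetate (CNP0169816.1) | CC(=O)O[C@H]1CC[C@]2(C)[C@H](CC[C@@](C)(OC(C)=O)[C@H]2CC[C@H]2[C@]3(C)CC[C@H](O)C(C)(C)O[C@H]3CC[C@]2(C)OC(C)=O)OC1(C)C | target

**Totals**
Total step count: 26.
Longest linear sequence: 17 steps (steps 1, 2, 12–24, 25, 26); the other branch is 13 steps (steps 1–11, 25, 26).

**Three steps most likely to fail, with fallbacks**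

Step 25 (the proposed new hydroalkylation). The risks are slow nickel-hydride insertion into the hindered alkene, hydrodeiodination of 39, and ionisation of the allylic acetate. The fallback uses known chemistry, sets out from 20 (with 39) and comes back at 40. Hydroboration of 20 with 9-BBN dimer (THF, 60 °C) puts boron on the exocyclic CH2 and hydrogen on C6 from the same open face. This gives (3S,5aS,6S,7R,9aS)-6-[(9-borabicyclo[3.3.1]nonan-9-yl)methyl]-2,2,5a,7-tetramethyldecahydro-1-benzoxepine-3,7-diyl diacetate F1. Without isolation, the alkylborane is joined to iodide 39 by a palladium-catalysed B-alkyl Suzuki–Miyaura alkyl–alkyl coupling [Pd(OAc)2, PCy3, K3PO4·H2O, THF, 25–40 °C] to give 40.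

Step 19 (allylsilane-terminated cascade). The risks are protodesilylation, epoxide rearrangement, or opening at the wrong epoxide first. The fallback sets out from 15 and comes back at 35; it reaches the exocyclic alkene by carbonyl methylenation instead of allylsilane termination.
- Silylation of the C3 hydroxyl (TBSCl, imidazole, DMF, 40 °C) gives methyl (3S,5aS,6S,9aS)-3-{[tert-butyl(dimethyl)silyl]oxy}-2,2,5a-trimethyl-7-oxodecahydro-1-benzoxepine-6-carboxylate F2.
- LiAlH4 (THF, 0 °C) reduces ketone and ester to (3S,5aS,6R,7R,9aS)-3-{[tert-butyl(dimethyl)silyl]oxy}-6-(hydroxymethyl)-2,2,5a-trimethyldecahydro-1-benzoxepin-7-ol F3 (major C7 epimer; this centre is removed again).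
- Selective acylation of the primary hydroxyl (t-BuCOCl, pyridine, −20 °C) gives [(3S,5aS,6R,7R,9aS)-3-{[tert-butyl(dimethyl)silyl]oxy}-7-hydroxy-2,2,5a-trimethyldecahydro-1-benzoxepin-6-yl]methyl 2,2-dimethylpropanoate F4.
- Dess–Martin oxidation gives [(3S,5aS,6R,9aS)-3-{[tert-butyl(dimethyl)silyl]oxy}-2,2,5a-trimethyl-7-oxodecahydro-1-benzoxepin-6-yl]methyl 2,2-dimethylpropanoate F5.
- Non-basic methylenation (Zn, CH2Br2, TiCl4, THF/CH2Cl2, 0 → 25 °C), chosen to avoid β-elimination of pivalate, gives 35.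

Step 7 (cascade ended by the β-silyloxy enoate). The risks are low nucleophilicity of the push–pull enol ether and cyclisation through oxygen. The fallback sets out from 34 and comes back at 18; it takes the bicyclic core from the allylsilane cascade. Ozonolysis of the exocyclic alkene of 34 (O3, CH2Cl2/MeOH, −78 °C; then Me2S) gives [(3S,5aS,6R,9aS)-3-hydroxy-2,2,5a-trimethyl-7-oxodecahydro-1-benzoxepin-6-yl]methyl 2,2-dimethylpropanoate F6. Treatment with DBU (CH2Cl2, 25 °C) eliminates pivalic acid by an E1cB pathway to give 18.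

**Further compounds**
F1 | step 25 | (3S,5aS,6S,7R,9aS)-6-[(9-borabicyclo[3.3.1]nonan-9-yl)methyl]-2,2,5a,7-tetramethyldecahydro-1-benzoxepine-3,7-diyl diacetate | CC(=O)O[C@H]1CC[C@]2(C)[C@H](CC[C@@](C)(OC(C)=O)[C@H]2CB3C4CCCC3CCC4)OC1(C)C
F2 | step 19 | methyl (3S,5aS,6S,9aS)-3-{[tert-butyl(dimethyl)silyl]oxy}-2,2,5a-trimethyl-7-oxodecahydro-1-benzoxepine-6-carboxylate | CC(C)(C)[Si](C)(C)O[C@H]1CC[C@]2(C)[C@H](CCC(=O)[C@H]2C(=O)OC)OC1(C)C
F3 | step 19 | (3S,5aS,6R,7R,9aS)-3-{[tert-butyl(dimethyl)silyl]oxy}-6-(hydroxymethyl)-2,2,5a-trimethyldecahydro-1-benzoxepin-7-ol | CC(C)(C)[Si](C)(C)O[C@H]1CC[C@]2(C)[C@H](CC[C@@H](O)[C@H]2CO)OC1(C)C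
F4 | step 19 | [(3S,5aS,6R,7R,9aS)-3-{[tert-butyl(dimethyl)silyl]oxy}-7-hydroxy-2,2,5a-trimethyldecahydro-1-benzoxepin-6-yl]methyl 2,2-dimethylpropanoate | CC(C)(C)[Si](C)(C)O[C@H]1CC[C@]2(C)[C@H](CC[C@@H](O)[C@H]2COC(=O)C(C)(C)C)OC1(C)C
F5 | step 19 | [(3S,5aS,6R,9aS)-3-{[tert-butyl(dimethyl)silyl]oxy}-2,2,5a-trimethyl-7-oxodecahydro-1-benzoxepin-6-yl]methyl 2,2-dimethylpropanoate | CC(C)(C)[Si](C)(C)O[C@H]1CC[C@]2(C)[C@H](CCC(=O)[C@H]2COC(=O)C(C)(C)C)OC1(C)C
F6 | step 7 | [(3S,5aS,6R,9aS)-3-hydroxy-2,2,5a-trimethyl-7-oxodecahydro-1-benzoxepin-6-yl]methyl 2,2-dimethylpropanoate | O[C@H]1CC[C@]2(C)[C@H](CCC(=O)[C@H]2COC(=O)C(C)(C)C)OC1(C)C
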